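1. Cuts, in retrosynthetic order: (a) the C1′–C2′ bond between the benzylic CH2 on C6 and the alkenyl CH, together with the C3′–CH3 bond, both made in one operation from a terminal alkyne; (b) the C2–aryl bond (conjugate arylation of a chromone); (c) the C6–CH2OH and C6–I bonds on 5,7-dihydroxychromone; (d) in the chain, the C6′ carbinol (ketone reduction) and the C6′–C7′ acyl bond.
2. Enabling feature: C1′ is a benzylic carbon on C6 of the A ring, flanked by the C5 and C7 oxygens, and C2′=C3′(CH3) is an E-trisubstituted alkene, i.e. the retron of a syn-methylmetalation of a terminal C2′≡C3′ alkyne. A 2-methylalk-1-enylalane and a benzylic chloride therefore meet exactly at this bond.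
3. Forward: the A and C rings come from 5,7-dihydroxychromone; the free 5-OH steers iodination to C6, and a Stille hydroxymethylation installs C1′. The B ring is added, and the C ring saturated, by Rh-catalysed 1,4-arylation. The chain is joined last, followed by global deprotection.
4. Stereochemistry: C2 (S) from the chiral Rh catalyst; C6′ (R) from a CBS reduction; 2′E from syn carboalumination with retention in the coupling.
5. Locants: chain atoms C1′–C8′ (C1′ on C6); the aryl ring on C2 is the B ring.

Key step: step 13

Assumption: the absolute sense of steps 3 and 11 is taken from the accepted models (CBS; Rh/biaryl-bisphosphine 1,4-addition) and would be checked on the first batch, the mirror-image catalyst being used if it proves opposite.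

Step 1
Reactants: 1 pent-4-ynoic acid
Product: 3 N-methoxy-N-methylpent-4-ynamide, via acylimidazole 2 (not isolated)
Conditions: CDI (1.1 equiv), CH2Cl2, rt; then MeNH(OMe)·HCl (1.2 equiv), rt
Reagents that add atoms: N,O-dimethylhydroxylamine hydrochloride (CNOC.Cl)
Why: Amide formation through the acylimidazole is neutral and leaves the terminal alkyne untouched; the Weinreb amide is chosen because its chelated adduct stops a Grignard addition at the ketone.

Step 2
Reactants: 3 N-methoxy-N-methylpent-4-ynamide
Product: 4 2-methylhept-1-en-6-yn-3-one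
Conditions: isopropenylmagnesium bromide (2.2 equiv), THF, −20 → 0 °C; inverse quench into cold 1 M HCl
Reagents that add atoms: isopropenylmagnesium bromide (C=C(C)[Mg]Br)
Why: Weinreb ketone synthesis, in which the stable magnesium chelate prevents over-addition; the extra Grignard reagent covers deprotonation of the alkyne C–H, and the cold acidic quench protonates the released amine before it can add to the enone.

Step 3
Reactants: 4 2-methylhept-1-en-6-yn-3-one
Product: 5 (3R)-2-methylhept-1-en-6-yn-3-ol
Conditions: (S)-Me-CBS (0.2 equiv), catecholborane (1.5 equiv), toluene, −78 °C; MeOH, then aqueous work-up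
Reagents that add atoms: none
Why: Corey–Bakshi–Shibata reduction in which the isopropenyl group takes the role of the large substituent, so that the (S)-catalyst should deliver hydride to the face giving the (R)-carbinol; catecholborane at −78 °C does not hydroborate the alkyne or the alkene.

Step 4
Reactants: 5 (3R)-2-methylhept-1-en-6-yn-3-ol
Product: 6 tert-butyldimethyl{[(3R)-2-methylhept-1-en-6-yn-3-yl]oxy}silane
Conditions: TBSCl, imidazole, DMF, rt
Reagents that add atoms: tert-butyldimethylsilyl chloride (CC(C)(C)[Si](C)(C)Cl)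
Why: Standard silylation of a secondary alcohol; the TBS ether keeps the hydroxyl from consuming Me3Al and from ionising, and it falls in the final acid step.

Step 5
Reactants: 7 5,7-dihydroxy-4H-chromen-4-one
Product: 8 5-hydroxy-7-(methoxymethoxy)-4H-chromen-4-one
Conditions: MOMCl (1.1 equiv), i-Pr2NEt, CH2Cl2, 0 °C
Reagents that add atoms: chloromethyl methyl ether (COCCl)
Why: Selective O-alkylation of the acidic, non-chelated 7-OH, while the 5-OH stays locked in its hydrogen bond to the C4 carbonyl.

Step 6
Reactants: 8 5-hydroxy-7-(methoxymethoxy)-4H-chromen-4-one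
Product: 9 5-hydroxy-6-iodo-7-(methoxymethoxy)-4H-chromen-4-one
Conditions: BnMe3N·ICl2 (1.05 equiv), CaCO3, CH2Cl2/MeOH, rt
Reagents that add atoms: benzyltrimethylammonium dichloroiodate (C[N+](C)(C)Cc1ccccc1.Cl[I-]Cl)
Why: Electrophilic aromatic iodination of the phloroglucinol-type A ring goes ortho to the free, chelated 5-OH, i.e. at C6, as is known for 5-hydroxy-7-alkoxychromen-4-ones with this reagent; CaCO3 takes up the HCl so that the MOM ether is kept.

Step 7
Reactants: 9 5-hydroxy-6-iodo-7-(methoxymethoxy)-4H-chromen-4-one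
Product: 10 6-iodo-5,7-bis(methoxymethoxy)-4H-chromen-4-one
Conditions: NaH, MOMCl, DMF, 0 °C → rt
Reagents that add atoms: chloromethyl methyl ether (COCCl)
Why: Williamson alkylation of the sodium phenoxide caps the hindered 5-OH, so that a later leaving group on the C6 methylene cannot be expelled as an ortho-quinone methide and no acidic phenol meets the alane; the chromone has no stereocentre that base could harm.

Step 8
Reactants: 10 6-iodo-5,7-bis(methoxymethoxy)-4H-chromen-4-one
Product: 11 6-(hydroxymethyl)-5,7-bis(methoxymethoxy)-4H-chromen-4-one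
Conditions: Bu3SnCH2OH (1.5 equiv), Pd(PPh3)4 (10 mol %), 1,4-dioxane, 100 °C
Reagents that add atoms: (tributylstannyl)methanol (CCCC[Sn](CCCC)(CCCC)CO)
Why: Stille coupling with (tributylstannyl)methanol transfers the hydroxymethyl group selectively (the α-oxygen speeds its transmetalation over butyl) under neutral conditions that the acetals and the chromone tolerate.

Step 9
Reactants: 12 4-bromo-2-methoxyphenol
Product: 13 4-bromo-2-methoxy-1-(methoxymethoxy)benzene
Conditions: MOMCl, i-Pr2NEt, CH2Cl2, 0 °C → rt
Reagents that add atoms: chloromethyl methyl ether (COCCl)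
Why: Routine O-alkylation of a phenol; the MOM group matches those on the A ring so that one final operation removes all of them.

Step 10
Reactants: 13 4-bromo-2-methoxy-1-(methoxymethoxy)benzene
Product: 15 [3-methoxy-4-(methoxymethoxy)phenyl]boronic acid, via aryllithium 14 (not isolated)
Conditions: n-BuLi, THF, −78 °C; B(Oi-Pr)3, −78 °C → rt; aq. NH4Cl
Reagents that add atoms: triisopropyl borate (CC(C)OB(OC(C)C)OC(C)C); water (O)
Why: Bromine–lithium exchange at −78 °C is faster than ortho-lithiation next to the OMOM group, and borylation followed by near-neutral hydrolysis gives the boronic acid with the acetal intact.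

Step 11
Reactants: 11 6-(hydroxymethyl)-5,7-bis(methoxymethoxy)-4H-chromen-4-one; 15 [3-methoxy-4-(methoxymethoxy)phenyl]boronic acid
Product: 16 (2S)-6-(hydroxymethyl)-2-[3-methoxy-4-(methoxymethoxy)phenyl]-5,7-bis(methoxymethoxy)-2,3-dihydro-4H-chromen-4-one
Conditions: [Rh(OH)(cod)]2 (3 mol %), (S)-MeO-F12-BIPHEP (7 mol %), 15 (3 equiv), CH2Cl2/H2O, 30 °C
Reagents that add atoms: none
Why: Hayashi–Miyaura-type Rh-catalysed asymmetric 1,4-addition of an arylboronic acid to a chromone, in which the electron-poor (S)-biaryl bisphosphine should make the aryl–Rh species add to the face of C2 that gives the (2S)-flavanone and suppress 1,2-addition; no base is added, so the new centre cannot epimerise by retro-oxa-Michael opening, and the free primary alcohol and the acetals are tolerated.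

Step 12
Reactants: 16 (2S)-6-(hydroxymethyl)-2-[3-methoxy-4-(methoxymethoxy)phenyl]-5,7-bis(methoxymethoxy)-2,3-dihydro-4H-chromen-4-one
Product: 18 (2S)-6-(chloromethyl)-2-[3-methoxy-4-(methoxymethoxy)phenyl]-5,7-bis(methoxymethoxy)-2,3-dihydro-4H-chromen-4-one, via mesylate 17 (not isolated)
Conditions: MsCl, LiCl, 2,4,6-collidine, DMF, 0 °C; cold aqueous work-up, used crude at once
Reagents that add atoms: lithium chloride ([Li+].[Cl-])
Why: Mesylation followed by chloride displacement at a benzylic carbon activated by two ortho oxygens; the hindered weak base does not enolise the flavanone, so C2 is kept, and the labile chloride is used without chromatography.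

Step 13
Reactants: 6 tert-butyldimethyl{[(3R)-2-methylhept-1-en-6-yn-3-yl]oxy}silane; 18 (2S)-6-(chloromethyl)-2-[3-methoxy-4-(methoxymethoxy)phenyl]-5,7-bis(methoxymethoxy)-2,3-dihydro-4H-chromen-4-one
Product: 20 (2S)-6-[(2E,6R)-6-(tert-butyldimethylsilyloxy)-3,7-dimethylocta-2,7-dien-1-yl]-2-[3-methoxy-4-(methoxymethoxy)phenyl]-5,7-bis(methoxymethoxy)-2,3-dihydro-4H-chromen-4-one, via alkenylalane 19 (not isolated)
Conditions: 6 (1.6 equiv), Me3Al (3.2 equiv), Cp2ZrCl2 (0.4 equiv), ClCH2CH2Cl, 0 °C → rt; volatiles removed in vacuo; then 18 (1.0 equiv), Pd(PPh3)4 (5 mol %), THF, 0 °C → rt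
Reagents that add atoms: trimethylaluminium (C[Al](C)C)
Why: Cp2ZrCl2-catalysed syn-methylalumination of the terminal alkyne of 6 places CH3 on the internal and AlMe2 on the terminal carbon to give the (E)-alkenylalane 19; Pd(0) then inserts into the benzylic C–Cl bond of 18 (made reactive by the O5 and O7 ether oxygens ortho to C6), the alkenyl group passes from Al to Pd with retention, and reductive elimination forms C1′–C2′. The closest known reaction type is the one-pot carboalumination/Negishi coupling established for 2-methylalk-1-enylalanes and polyoxygenated benzylic chlorides. No ring is closed and no stereocentre is created; the 2′E geometry follows from syn addition and stereoretentive coupling, and C2 and C6′ are not touched. The selectivities needed are regiocontrol in the carbometalation (secured by the terminal alkyne; the 1,1-disubstituted C7′=C8′ alkene is inert to Me3Al/Zr) and chemoselectivity for the benzylic chloride over the C4 ketone and the MOM acetals. The latter is secured by stripping excess Me3Al before the coupling, by THF complexation of the alane and by the speed of the catalytic cycle at 0 °C.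

Step 14
Reactants: 20 (2S)-6-[(2E,6R)-6-(tert-butyldimethylsilyloxy)-3,7-dimethylocta-2,7-dien-1-yl]-2-[3-methoxy-4-(methoxymethoxy)phenyl]-5,7-bis(methoxymethoxy)-2,3-dihydro-4H-chromen-4-one
Product: 21 (2S)-5,7-dihydroxy-2-(4-hydroxy-3-methoxyphenyl)-6-[(2E,6R)-6-hydroxy-3,7-dimethylocta-2,7-dien-1-yl]-2,3-dihydro-4H-chromen-4-one
Conditions: 3 M aq. HCl/MeOH/THF, 45 °C
Reagents that add atoms: none
Why: Acid-catalysed acetal exchange removes the three MOM groups (the one at O5 first) and solvolyses the TBS ether in the same operation; dilute acid and moderate temperature are chosen to keep phenol-to-alkene cyclisation, ionisation at C6′ and opening of the C ring slow.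

Compound list
1 | pent-4-ynoic acid | C#CCCC(=O)O | starting material
2 | 1-(1H-imidazol-1-yl)pent-4-yn-1-one (acylimidazole) | C#CCCC(=O)n1ccnc1 | intermediate (not isolated)
3 | N-methoxy-N-methylpent-4-ynamide | C#CCCC(=O)N(C)OC | intermediate
4 | 2-methylhept-1-en-6-yn-3-one | C=C(C)C(=O)CCC#C | intermediate
5 | (3R)-2-methylhept-1-en-6-yn-3-ol | C=C(C)[C@H](O)CCC#C | intermediate
6 | tert-butyldimethyl{[(3R)-2-methylhept-1-en-6-yn-3-yl]oxy}silane | C=C(C)[C@H](O[Si](C)(C)C(C)(C)C)CCC#C | intermediate
7 | 5,7-dihydroxy-4H-chromen-4-one | O=c1ccoc2cc(O)cc(O)c12 | starting material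
8 | 5-hydroxy-7-(methoxymethoxy)-4H-chromen-4-one | O=c1ccoc2cc(OCOC)cc(O)c12 | intermediate
9 | 5-hydroxy-6-iodo-7-(methoxymethoxy)-4H-chromen-4-one | O=c1ccoc2cc(OCOC)c(I)c(O)c12 | intermediate
10 | 6-iodo-5,7-bis(methoxymethoxy)-4H-chromen-4-one | O=c1ccoc2cc(OCOC)c(I)c(OCOC)c12 | intermediate
11 | 6-(hydroxymethyl)-5,7-bis(methoxymethoxy)-4H-chromen-4-one | O=c1ccoc2cc(OCOC)c(CO)c(OCOC)c12 | intermediate
12 | 4-bromo-2-methoxyphenol | COc1cc(Br)ccc1O | starting material
13 | 4-bromo-2-methoxy-1-(methoxymethoxy)benzene | COCOc1ccc(Br)cc1OC | intermediate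
14 | [3-methoxy-4-(methoxymethoxy)phenyl]lithium | COCOc1ccc([Li])cc1OC | intermediate (not isolated)
15 | [3-methoxy-4-(methoxymethoxy)phenyl]boronic acid | COCOc1ccc(B(O)O)cc1OC | intermediate
16 | (2S)-6-(hydroxymethyl)-2-[3-methoxy-4-(methoxymethoxy)phenyl]-5,7-bis(methoxymethoxy)-2,3-dihydro-4H-chromen-4-one | O=C1C[C@@H](c3ccc(OCOC)c(OC)c3)Oc2cc(OCOC)c(CO)c(OCOC)c12 | intermediate
17 | {(2S)-2-[3-methoxy-4-(methoxymethoxy)phenyl]-5,7-bis(methoxymethoxy)-4-oxo-3,4-dihydro-2H-chromen-6-yl}methyl methanesulfonate | O=C1C[C@@H](c3ccc(OCOC)c(OC)c3)Oc2cc(OCOC)c(COS(C)(=O)=O)c(OCOC)c12 | intermediate (not isolated)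
18 | (2S)-6-(chloromethyl)-2-[3-methoxy-4-(methoxymethoxy)phenyl]-5,7-bis(methoxymethoxy)-2,3-dihydro-4H-chromen-4-one | O=C1C[C@@H](c3ccc(OCOC)c(OC)c3)Oc2cc(OCOC)c(CCl)c(OCOC)c12 | intermediate
19 | [(1E,5R)-5-(tert-butyldimethylsilyloxy)-2,6-dimethylhepta-1,6-dien-1-yl]dimethylalane | C=C(C)[C@H](O[Si](C)(C)C(C)(C)C)CC/C(C)=C/[Al](C)C | intermediate (not isolated)
20 | (2S)-6-[(2E,6R)-6-(tert-butyldimethylsilyloxy)-3,7-dimethylocta-2,7-dien-1-yl]-2-[3-methoxy-4-(methoxymethoxy)phenyl]-5,7-bis(methoxymethoxy)-2,3-dihydro-4H-chromen-4-one | C=C(C)[C@H](O[Si](C)(C)C(C)(C)C)CC/C(C)=C/Cc1c(OCOC)cc2c(c1OCOC)C(=O)C[C@@H](c1ccc(OCOC)c(OC)c1)O2 | intermediate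
21 | (2S)-5,7-dihydroxy-2-(4-hydroxy-3-methoxyphenyl)-6-[(2E,6R)-6-hydroxy-3,7-dimethylocta-2,7-dien-1-yl]-2,3-dihydro-4H-chromen-4-one | C=C(C)[C@H](O)CC/C(C)=C/Cc1c(O)cc2c(c1O)C(=O)C[C@@H](c1ccc(O)c(OC)c1)O2 | target

Total step count: 14.
Longest linear sequence: 8 steps (steps 5, 6, 7, 8, 11, 12, 13, 14; 7 → 8 → 9 → 10 → 11 → 16 → 18 → 20 → 21).

Steps most likely to fail

Step 13. Al–C bonds (alkenyl or residual methyl) may add to the C4 carbonyl, or the Lewis-acidic aluminium species may ionise the benzylic chloride so that Friedel–Crafts self-alkylation outruns oxidative addition. The fallback sets out from 6 and comes back at 20. Alane 19, made as in step 13, is quenched with N-bromosuccinimide at −78 °C to give, with retention of geometry, the (E)-alkenyl bromide F1, which is isolated. F1 and chloride 18 are then joined by nickel-catalysed reductive cross-electrophile coupling (NiBr2·glyme, 4,4′-di-tert-butyl-2,2′-bipyridine, Mn powder, NaI, DMA, rt) to give 20. Both partners are then electrophiles, the medium is neutral, and no main-group organometallic meets the ketone.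

Step 11. Conjugate addition to the hindered, electron-rich chromone may be slow, so that protodeboronation and 1,2-addition compete, or facial selectivity may be insufficient. The fallback sets out from 11 (with 15) and comes back at 16. Arylation without a chiral ligand ([Rh(OH)(cod)]2, dioxane/H2O, 50 °C) should give the racemic flavanone F2. Kinetic resolution by Noyori-type asymmetric transfer hydrogenation (Cp*RhCl[(R,R)-TsDPEN], HCO2H/Et3N, EtOAc, 40 °C, stopped just past half conversion) should then reduce the (2R)-enantiomer to the cis-(2R,4R)-flavan-4-ol F3 and leave the (2S)-ketone 16, which is separated by chromatography. The sense of the resolution follows the usual model for this catalyst and would be checked.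

Step 14. Under protic acid a free phenol may cyclise onto the C2′=C3′ alkene, the allylic C6′–O bond may ionise, or the C ring may open and re-close with loss of configuration at C2. The fallback sets out from 20 and comes back at 21, and unveils the two kinds of hydroxyl in separate, non-protic stages. ZnBr2/n-PrSH (CH2Cl2, 0 °C, minutes) cleaves the aryl MOM ethers by thiol capture of the oxocarbenium ion while the silyl group still keeps C6′ from ionising, giving the triphenol silyl ether F4. Fluoride buffered with acetic acid (TBAF/AcOH, THF, 0 °C) then frees the C6′ alcohol to give 21.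

Further compounds
F1 | step 13 | tert-butyl{[(3R,6E)-7-bromo-2,6-dimethylhepta-1,6-dien-3-yl]oxy}dimethylsilane | C=C(C)[C@H](O[Si](C)(C)C(C)(C)C)CC/C(C)=C/Br
F2 | step 11 | rac-6-(hydroxymethyl)-2-[3-methoxy-4-(methoxymethoxy)phenyl]-5,7-bis(methoxymethoxy)-2,3-dihydro-4H-chromen-4-one | O=C1CC(c3ccc(OCOC)c(OC)c3)Oc2cc(OCOC)c(CO)c(OCOC)c12
F3 | step 11 | (2R,4R)-6-(hydroxymethyl)-2-[3-methoxy-4-(methoxymethoxy)phenyl]-5,7-bis(methoxymethoxy)-3,4-dihydro-2H-chromen-4-ol | O[C@@H]1C[C@H](c3ccc(OCOC)c(OC)c3)Oc2cc(OCOC)c(CO)c(OCOC)c12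
F4 | step 14 | (2S)-6-[(2E,6R)-6-(tert-butyldimethylsilyloxy)-3,7-dimethylocta-2,7-dien-1-yl]-5,7-dihydroxy-2-(4-hydroxy-3-methoxyphenyl)-2,3-dihydro-4H-chromen-4-one | C=C(C)[C@H](O[Si](C)(C)C(C)(C)C)CC/C(C)=C/Cc1c(O)cc2c(c1O)C(=O)C[C@@H](c1ccc(O)c(OC)c1)O2
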